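## Structural features

The target is an achiral flavone: a 4H-chromen-4-one (benzo ring A fused to pyranone ring C) that carries aryl ring B at C2 through the single bond C2–C1'. Ring A has methoxy groups at C5 and C6, so C8a, C4a, C5 and C6 form a contiguous tetrasubstituted arene in which the carbonyl-bearing C4a lies between the two oxygenated carbons C8a and C5. Ring B has methoxy groups at C2', C3', C5' and C6' and a single hydrogen at C4'. It is therefore 1,2,4,5-tetramethoxybenzene less one hydrogen, and that arene has only two C–H bonds, which are homotopic. There is no stereocenter, and because ring B is symmetric about the C1'–C4' axis the twisted C2–C1' bond raises no atropisomerism. The fragile points are the six aryl methyl ethers (the C5 ether, peri to the carbonyl, is the most labile toward Lewis acids), the pyranone ring (opened at C2 by hydroxide) and the very electron-rich ring B (oxidizable to a quinone). The real difficulty is twofold: the C2–C1' bond is flanked on ring B by two ortho methoxy groups, and the 5,6-pattern of ring A is the one that electrophilic acylation of a 3,4-dioxygenated phenol does not give. The key step exploits the first feature: C1' is one of two identical C–H carbons of a commercial arene and C2 of the pyranone carries a hydrogen, so the C2–C1' bond can be made by a twofold C–H coupling of two unfunctionalized partners with no regiochemical question on ring B.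

## Logic of the disconnections

**9 to 7 + 8.** The bond cut is C2–C1'. C1' of 9 corresponds to either of the two homotopic C–H carbons of 8, and C2 of 7 carries a hydrogen, so neither side needs a halogen, metal or carbonyl handle. Cutting here also puts the most hindered bond of 9 last, so no earlier step has to carry a di-ortho-substituted aryl group through a condensation. The gain is that a 21-carbon target falls into an 11-carbon and a 10-carbon piece, the latter commercial. The demand on the forward step is that the coupling takes C2–H and not C3–H of 7, stops after one arylation of 8, tolerates two ortho methoxy groups at the new bond, and uses an oxidant that does not turn 8 into a quinone.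

**7 to 5 (through 6).** The bond cut is O1–C2 of ring C, with the C–N bond of 5 standing in its place. A ring C that is unsubstituted at C2 and C3 is the addition–elimination product of a phenol oxygen and a β-aminovinyl ketone, and the acid that frees the phenol also drives the closure. The gain is that the bicycle becomes a monocyclic aryl ketone with a three-carbon chain. The demand is that the acid cleaves the acetal and closes the ring without touching the methyl ethers.

**5 to 4.** The bond cut is C2=C3 (flavone numbering), that is the bond between the methyl carbon of 4 and a one-carbon unit delivered by a formamide acetal. The gain is reduction to a methyl ketone. The demand is a condensation at the methyl group of a ketone whose carbonyl is flanked by two ortho substituents; the methyl group itself lies outside them.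

**4 to 2 (through 3).** The bond cut is C4–C4a, the aryl–acyl bond. C4a sits between the oxygen-bearing carbons C8a and C5, which is the site where two ortho-directing oxygen groups cooperate in a lithiation. An electrophilic acylation of 1 or 2 would instead go para to a methoxy group and lead to the 6,7-pattern. The gain is that the contiguous tetrasubstituted ring A comes from a 1,2,4-trisubstituted arene. The demand is lithiation only at the carbon between the two oxygens, and an acetyl donor that stops at the ketone.

**2 to 1.** The bond cut is the O–CH2 bond of the acetal. The phenol must be masked by a group that survives an alkyllithium, strengthens the ortho direction and falls off under the acid of the ring closure. The gain is that 1 is commercial. The demand is only a clean O-alkylation.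

## Other disconnections considered

**Alternative 1:** (the first that comes to mind) Cut C2–C3 and O1–C2.
- Forward key step: Claisen–Schmidt condensation of 1-(6-hydroxy-2,3-dimethoxyphenyl)ethan-1-one A1 (from 4 by acetal cleavage) with 2,3,5,6-tetramethoxybenzaldehyde A2 (from 8 by lithiation and formylation) to the 2'-hydroxychalcone A3, followed by oxidative cyclization to 9.
- Ground for not choosing it: A2 has to be made from the same arene 8 that the chosen plan uses directly, so a carbon handle is installed only to be consumed.
- Ring B would enter as an aldehyde shielded by two ortho methoxy groups and would later be a β-aryl group twisted out of conjugation, which should slow both the aldol step and the oxa-Michael closure.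
- The sequence is one step longer, and its key step is the one most chemists would draw first.

**Alternative 2:** Cut C4–C4a, C3–C4 and O1–C2.
- Forward key step: carbonylative Sonogashira coupling of 2-iodo-3,4-dimethoxyphenol A4 with 3-ethynyl-1,2,4,5-tetramethoxybenzene A5 to the ynone A6, followed by 6-endo-dig closure to 9.
- Ground for not choosing it: both partners need handles. A4 requires the same directed lithiation as step 2 plus iodination and deprotection, and A5 requires about three steps from 8.
- Oxidative addition would have to occur at a C–I bond flanked by two oxygen substituents.
- A6 can close in the 5-exo-dig mode at the alkyne carbon next to the carbonyl as well as in the required 6-endo-dig mode, and the electron-rich, twisted aryl group lowers the electrophilicity of the β-carbon that the 6-endo mode needs.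
- The plan is about three steps longer.

**Alternative 3:** Ring A carried partly saturated and aromatized late.
- Forward key step: C-acylation of cyclohexane-1,3-dione A7 with an activated form of 3-(2,3,5,6-tetramethoxyphenyl)prop-2-ynoic acid A8 and cyclization to the 7,8-dihydrochromene-4,5-dione A9. Oxygenation at C6 α to the C5 ketone, dehydrogenation to the 5,6-dihydroxyflavone A10 and double O-methylation would follow.
- Attraction: the C5 carbonyl fixes the 5,6-oxygenation pattern without any arene regiochemistry.
- Ground for not choosing it: it needs three oxidation-level adjustments on ring A in the presence of the oxidation-prone ring B, and methylation of a chelated 5-hydroxyl.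
- A8 alone costs about three steps from 8, so the plan runs to roughly nine steps against five.

Key step: step 5

Assumption: 1 and 8 are taken as commercial; flavone numbering (O1, C2 to C8a, C1' to C6') is used for the target and its chromone precursor.

## Steps

**Step 1**
Reactants: 1 3,4-dimethoxyphenol
Product: 2 1,2-dimethoxy-4-(methoxymethoxy)benzene
Conditions: MOMCl, i-Pr2NEt, CH2Cl2, 0 °C to rt
Reagents that add atoms: chloromethyl methyl ether, COCCl
Why: O-alkylation of the phenol by the oxocarbenium-forming chloride (Williamson-type etherification); the acetal is stable to n-BuLi, is the stronger ortho-director for step 2 and is removed by the acid of step 4.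

**Step 2**
Reactants: 2 1,2-dimethoxy-4-(methoxymethoxy)benzene
Product: 4 1-[2,3-dimethoxy-6-(methoxymethoxy)phenyl]ethan-1-one, via aryllithium 3 (not isolated)
Conditions: n-BuLi, TMEDA, THF, 0 °C; then MeC(O)N(OMe)Me, −78 °C to rt; then H2O
Reagents that add atoms: n-butyllithium, CCCC[Li] (lithium of 3 only); N-methoxy-N-methylacetamide, CC(=O)N(C)OC
Why: Directed ortho-metalation: the acetal oxygen and the neighbouring methoxy oxygen both coordinate lithium and both acidify the C–H between them (C3 of 2), so deprotonation should occur there and not at the two singly activated positions. Acylation of 3 by the N-methoxy-N-methyl amide (Weinreb ketone synthesis) stops at the ketone because the chelated tetrahedral adduct survives until the water quench.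

**Step 3**
Reactants: 4 1-[2,3-dimethoxy-6-(methoxymethoxy)phenyl]ethan-1-one
Product: 5 (E)-3-(dimethylamino)-1-[2,3-dimethoxy-6-(methoxymethoxy)phenyl]prop-2-en-1-one
Conditions: Me2NCH(OMe)2 (neat), 110 °C
Reagents that add atoms: N,N-dimethylformamide dimethyl acetal, COC(OC)N(C)C
Why: Enaminone formation by condensation of the methyl ketone with the formamide acetal: the enolate adds to the formamidinium ion and loss of methanol gives the push–pull enaminone, whose E geometry is the thermodynamically favoured one. The reacting methyl group lies outside the two ortho substituents, and the acetal protecting group is inert to these conditions.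

**Step 4**
Reactants: 5 (E)-3-(dimethylamino)-1-[2,3-dimethoxy-6-(methoxymethoxy)phenyl]prop-2-en-1-one
Product: 7 5,6-dimethoxy-4H-chromen-4-one, via phenol enaminone 6 (not isolated)
Conditions: conc. HCl, MeOH, 60 °C
Reagents that add atoms: none
Why: Acid cleaves the methoxymethyl acetal, with methanol trapping the methoxymethyl cation as dimethoxymethane. The freed phenol of 6 adds to the β-carbon of the protonated enaminone in a 6-endo-trig oxa-Michael closure and dimethylamine is expelled (addition–elimination), which forms ring C. Aryl methyl ethers should be stable to methanolic HCl at this temperature.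

**Step 5**
Reactants: 7 5,6-dimethoxy-4H-chromen-4-one; 8 1,2,4,5-tetramethoxybenzene (in excess)
Product: 9 5,6-dimethoxy-2-(2,3,5,6-tetramethoxyphenyl)-4H-chromen-4-one (5,6,2',3',5',6'-hexamethoxyflavone, the target)
Conditions: 8 (5 equiv), Pd(O2CCF3)2 (0.2 equiv), AgOAc (3 equiv), CsO2CCMe3 (1 equiv), Me3CCO2H, 110 °C
Reagents that add atoms: none
Why: Twofold C–H (cross-dehydrogenative) coupling of a chromone C2–H with an arene C–H under a divalent palladium carboxylate and a silver carboxylate oxidant, a known reaction type for the 2-arylation of chromones. Mechanism: the palladium carboxylate palladates 8 by concerted metalation–deprotonation at one of its two homotopic C–H bonds, which are the most electron-rich and, through two ortho oxygens, the most acidic aryl C–H bonds in the flask; the aryl–palladium species then inserts C2=C3 of 7 with the aryl group going to the electrophilic C2 and palladium to C3 as an enolate, and after C-/O-enolate equilibration syn β-hydride elimination of H–C2 restores the pyranone. The zerovalent palladium set free is returned to the divalent state by AgOAc. No ring is closed and no stereocenter is formed. Site selectivity on 8 is fixed by symmetry, so 9 is the only possible mono-arylation product. C2 over C3 on 7 follows from the polarity of the insertion (aryl to the β-carbon of the vinylogous ester), and the carbonyl-directed peri palladation that chromones can undergo is shut off because C5 carries a methoxy group. Double arylation of 8 should be held back by the excess of 8 and by the electron-poor pyranone that 9 carries para to its remaining C4'–H. The two ortho methoxy groups at the new bond are small and can coordinate palladium, so the hindrance should slow but not stop the insertion, and unproductive protodepalladation only returns 8.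

## Compound list

1 | 3,4-dimethoxyphenol | COc1ccc(O)cc1OC | starting material
2 | 1,2-dimethoxy-4-(methoxymethoxy)benzene | COCOc1ccc(OC)c(OC)c1 | intermediate
3 | [2,3-dimethoxy-6-(methoxymethoxy)phenyl]lithium | [Li]c1c(OCOC)ccc(OC)c1OC | intermediate (not isolated)
4 | 1-[2,3-dimethoxy-6-(methoxymethoxy)phenyl]ethan-1-one | CC(=O)c1c(OCOC)ccc(OC)c1OC | intermediate
5 | (E)-3-(dimethylamino)-1-[2,3-dimethoxy-6-(methoxymethoxy)phenyl]prop-2-en-1-one | CN(C)/C=C/C(=O)c1c(OCOC)ccc(OC)c1OC | intermediate
6 | (E)-3-(dimethylamino)-1-(6-hydroxy-2,3-dimethoxyphenyl)prop-2-en-1-one | CN(C)/C=C/C(=O)c1c(O)ccc(OC)c1OC | intermediate (not isolated)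
7 | 5,6-dimethoxy-4H-chromen-4-one | COc1ccc2occc(=O)c2c1OC | intermediate
8 | 1,2,4,5-tetramethoxybenzene | COc1cc(OC)c(OC)cc1OC | starting material
9 | 5,6-dimethoxy-2-(2,3,5,6-tetramethoxyphenyl)-4H-chromen-4-one (5,6,2',3',5',6'-hexamethoxyflavone; achiral) | COc1cc(OC)c(OC)c(-c2cc(=O)c3c(OC)c(OC)ccc3o2)c1OC | target

## Step count and least certain steps

Total step count: 5. Longest linear sequence: 5 steps (1, 2, 4, 5, 7, 9); 8 enters in the last step.

**Step 5 (key step).**
- What may go wrong: palladation and insertion of the di-ortho-substituted arene may be slower than the competing processes. These are oxidative homocoupling of 8, oxidation of 8 toward a quinone by the silver salt at 110 °C, and palladation of ring A of 7 leading to self-coupling. The catalyst would then be used up without cross-coupling. A second arylation at C4'–H is the other risk.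
- Fallback (sets out from 8 and 7, comes back at 9): 8 would be deprotonated with n-BuLi (THF, 0 °C) to (2,3,5,6-tetramethoxyphenyl)lithium F1. With CuI (0.5 equiv, −40 °C) this would give lithium bis(2,3,5,6-tetramethoxyphenyl)cuprate F2. Conjugate addition of F2 to 7 in the presence of Me3SiCl (THF, −78 °C) would give the racemic silyl enol ether 5,6-dimethoxy-2-(2,3,5,6-tetramethoxyphenyl)-4-(trimethylsilyloxy)-2H-chromene F3. Dehydrogenation of crude F3 with DDQ (dioxane, rt) would remove H–C2 and the silyl group and give 9.
- This replaces the C–H/C–H coupling by a polar conjugate addition of a preformed aryl nucleophile followed by oxidation, both known operations on chromones and silyl enol ethers.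

**Step 2.**
- What may go wrong: proton transfer from the acetyl group of the amide to the hindered, basic aryllithium 3 instead of addition, which would return 2. Less likely is lithiation at the position activated by the acetal oxygen alone.
- Fallback (sets out from 2, comes back at 4): aryllithium 3, generated as in step 2, would be trapped with the far more electrophilic acetaldehyde (−78 °C) to give racemic 1-[2,3-dimethoxy-6-(methoxymethoxy)phenyl]ethan-1-ol F4. F4 would be oxidized with Dess–Martin periodinane (CH2Cl2, NaHCO3, rt) to 4.
- Acyl substitution is thus replaced by carbonyl addition and oxidation.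

**Step 3.**
- What may go wrong: slow condensation, because the electron-rich ketone, twisted out of the ring plane, enolizes reluctantly, with decomposition on prolonged heating in the formamide acetal.
- Fallback (sets out from 4, comes back at 7): Claisen formylation of 4 with ethyl formate and NaH (THF, 0 °C to rt) would give 3-[2,3-dimethoxy-6-(methoxymethoxy)phenyl]-3-oxopropanal F5, present as its sodium enolate. Treatment with conc. HCl in MeOH (60 °C) would remove the acetal and cyclodehydrate the hydroxy ketoaldehyde to 7.
- A strong base and an irreversible enolate formation thus replace the neutral thermal condensation.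

## Further compounds

F1 | step 5 | (2,3,5,6-tetramethoxyphenyl)lithium | [Li]c1c(OC)c(OC)cc(OC)c1OC
F2 | step 5 | lithium bis(2,3,5,6-tetramethoxyphenyl)cuprate | [Li+].COc1cc(OC)c(OC)c([Cu-]c2c(OC)c(OC)cc(OC)c2OC)c1OC
F3 | step 5 | 5,6-dimethoxy-2-(2,3,5,6-tetramethoxyphenyl)-4-(trimethylsilyloxy)-2H-chromene (racemic) | COc1cc(OC)c(OC)c(C2C=C(O[Si](C)(C)C)c3c(OC)c(OC)ccc3O2)c1OC
F4 | step 2 | 1-[2,3-dimethoxy-6-(methoxymethoxy)phenyl]ethan-1-ol (racemic) | CC(O)c1c(OCOC)ccc(OC)c1OC
F5 | step 3 | 3-[2,3-dimethoxy-6-(methoxymethoxy)phenyl]-3-oxopropanal (drawn as the keto aldehyde) | O=CCC(=O)c1c(OCOC)ccc(OC)c1OC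
A1 | alternative 1 | 1-(6-hydroxy-2,3-dimethoxyphenyl)ethan-1-one | CC(=O)c1c(O)ccc(OC)c1OC
A2 | alternative 1 | 2,3,5,6-tetramethoxybenzaldehyde | COc1cc(OC)c(OC)c(C=O)c1OC
A3 | alternative 1 | (E)-1-(6-hydroxy-2,3-dimethoxyphenyl)-3-(2,3,5,6-tetramethoxyphenyl)prop-2-en-1-one | COc1cc(OC)c(OC)c(/C=C/C(=O)c2c(O)ccc(OC)c2OC)c1OC
A4 | alternative 2 | 2-iodo-3,4-dimethoxyphenol | COc1ccc(O)c(I)c1OC
A5 | alternative 2 | 3-ethynyl-1,2,4,5-tetramethoxybenzene | COc1cc(OC)c(OC)c(C#C)c1OC
A6 | alternative 2 | 1-(6-hydroxy-2,3-dimethoxyphenyl)-3-(2,3,5,6-tetramethoxyphenyl)prop-2-yn-1-one | COc1cc(OC)c(OC)c(C#CC(=O)c2c(O)ccc(OC)c2OC)c1OC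
A7 | alternative 3 | cyclohexane-1,3-dione | O=C1CCCC(=O)C1
A8 | alternative 3 | 3-(2,3,5,6-tetramethoxyphenyl)prop-2-ynoic acid | COc1cc(OC)c(OC)c(C#CC(=O)O)c1OC
A9 | alternative 3 | 2-(2,3,5,6-tetramethoxyphenyl)-7,8-dihydro-4H-chromene-4,5(6H)-dione | COc1cc(OC)c(OC)c(C2=CC(=O)C3=C(O2)CCCC3=O)c1OC
A10 | alternative 3 | 5,6-dihydroxy-2-(2,3,5,6-tetramethoxyphenyl)-4H-chromen-4-one | COc1cc(OC)c(OC)c(-c2cc(=O)c3c(O)c(O)ccc3o2)c1OC
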